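## The problem

Target 15 is a 1,1,3-triarylpropane. C-1 of the chain carries ring A (4-methoxyphenyl) and ring C (2,6-dimethoxyphenyl). Ring C bears, para to C-1, an (E)-4-hydroxystyryl arm (ring D). C-3 carries ring B (4-hydroxy-2-methoxyphenyl). The rings are joined only through the saturated C-1–C-2–C-3 chain and one alkene.

The single stereocentre, C-1 (S), is a diarylmethine whose two aryl groups differ only in substitution pattern. No second stereocentre exists to direct it, so it must be set by a catalyst, at most with a temporary centre that is erased later. Once set, C-1 is safe only while no cation, radical or anion is generated at this doubly benzylic position.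

Six phenolic oxygens must be told apart: four are methyl ethers, two (ring B C-4 and ring D) are free. The electron-rich hydroxystilbene will not tolerate strong acid, hydride-transfer reduction, catalytic hydrogenation or oxidants, so it should appear late.

The enabling feature is that C-1 is benzylic to ring C, which has an oxygen on each ortho carbon, and C-3 is benzylic to ring B, which also has an ortho oxygen. Bonding one ring C oxygen to C-3 gives a 2,4-diarylchroman, the product of an ortho-quinone methide/ortho-hydroxystyrene cycloaddition. That O–C-3 bond is benzylic to an ortho,para-dioxygenated ring and can be removed again by ionic hydrogenation. The two oxygens the cycloaddition needs free are both methoxy groups in 15 and can be methylated afterwards.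

## Retrosynthesis

**Stilbene last.** Target 15 comes from acetate/silyl-protected stilbene 13 (through phenol 14). Stilbene 13 is cut at the ring C–vinyl bond into aryl bromide 11 and 4-acetoxystyrene 12 (Mizoroki–Heck). A ring C aldehyde for a Wittig reaction would not survive the Grignard step, and a stilbene carried from the start would not survive the acidic silane reduction. A bromide is inert to every earlier step. The forward reaction must give β-arylation with E geometry on a bromide that is electron-rich but unhindered.

**Open chain back to chroman.** Bromide 11 is the bis-methyl ether of bisphenol 10. Reconnecting the ring C oxygen of 10 to C-3 gives cis-2,4-diarylchroman 9. This turns an acyclic diarylmethine, for which no simple stereoselective bond construction is at hand, into a ring that a catalytic asymmetric cycloaddition can build. The forward reaction must cleave only the O–C-2 bond of the chroman and leave C-4, the aryl bromide and the silyl ether alone. That calls for ionic rather than catalytic hydrogenolysis.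

**Key disconnection.** Chroman 9 is cut at C-1–C-2 and O–C-3 (chroman C-4–C-3 and O-1–C-2) into ortho-quinone methide 8 and ortho-hydroxystyrene 7. Intermediate 8 is generated in the flask from racemic benzhydrol 4. Cutting only C-1–ring A (aryl addition to a quinone methide) would leave the chain and ring B still to be attached. The [4+2] makes two bonds and brings ring B with it. The forward reaction must select one face of the exocyclic carbon of 8, with head-to-tail regiochemistry.

Two spectator choices support this step:
- The ring B C-4 oxygen is a triisopropylsilyl ether. This keeps it distinct from the oxygens to be methylated and shields the two activated ring positions of 7 against Friedel–Crafts alkylation.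
- The ring C bromide is electronically mild and inert to acid.

**Benzhydrol.** Carbinol 4 is cut at C-1–ring A into salicylaldehyde 2 and 4-methoxyphenylmagnesium bromide 3. A racemic carbinol suffices because the centre is erased in 8. Aldehyde 2 comes from commercial 4-bromo-2,6-dimethoxybenzaldehyde 1 by chelation-directed mono-demethylation.

**Styrene.** Styrene 7 is cut at the vinyl C=C into aldehyde 6 (Wittig methylenation). Aldehyde 6 comes from 2,4-dihydroxybenzaldehyde 5 by silylation of the 4-hydroxyl, which is not hydrogen-bonded.

## Roads not taken

Alternative 1: Cut C-2–C-3 and C-1–ring A in a three-component radical carbo-arylation.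
- Forward step: with Cu(MeCN)4PF6 (monovalent copper) and a chiral bis(oxazoline), the radical from ring B α-bromo ester A3 adds to the terminus of ring C styrene A2. The resulting benzylic radical is arylated by 4-methoxyphenylboronic acid A4 to give butanoate A1.
- Merits: it is the most convergent assembly, with all four methyl ethers in place from the start. In protecting-group economy it is better than the chosen plan, which has to methylate after the key step and open a ring.
- Weak points: the C-1 radical is flanked by two ortho methoxy groups and twisted out of conjugation, and enantioselective capture at copper is established for simple styrenes, not for di-ortho-substituted ones. The ester in A1 sits on C-3, which is a methylene in 15, so hydrolysis and reductive decarboxylation must follow. A2 and A3 each need their own preparation.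
- Comparison: the chosen plan uses a cycloaddition class established for both partner types and removes no carbon afterwards. Step counts are similar.

Alternative 2: Cut the C-1–ring C bond at the oxidation level of a cyclohexane-1,3-dione.
- Forward step: dione ester A6 adds through its C-2 enol carbon to the β-carbon of enal A7, activated as an iminium ion by diphenylprolinol trimethylsilyl ether. The adduct closes to lactol A5.
- Merits: the stereo-defining event is among the most dependable in organocatalysis, since the enal β-carbon carries only ring A. In that respect it is better than the chosen plan. The ester also offers a palladium-free handle for the stilbene.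
- Weak points: A5 contains nothing of ring B. C-3 must receive an aryl nucleophile and lose its oxygen. The dione must be aromatised oxidatively and methylated, while C-1 can racemise by retro-Michael reaction. The ester must be reduced and olefinated. That is about eight to ten steps after the key step.
- Comparison: the chosen plan delivers ring B and the full chain in the key step and keeps ring C aromatic throughout.

Alternative 3: Cut C-1–ring A, C-1–C-2 and O–C-3 in one flask.
- Forward step: Grignard reagent 3 adds to O-Boc salicylaldehyde A9. The alkoxide takes over the Boc group and eliminates to an ortho-quinone methide, which is trapped by chiral vinyl ether A10 in a [4+2] to give acetal A8.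
- Merits: three bonds form in one operation under basic, cold conditions, so no acid-labile benzhydrol is isolated. Auxiliary control gives diastereomers that can be separated, so the absolute configuration is probably more secure than under catalyst control.
- Weak points: the auxiliary is stoichiometric. The dienophile supplies only C-2 and C-3, so ring B must be added to the acetal carbon and the oxygen removed, about three extra steps.
- Comparison: the chosen plan uses catalytic chirality and brings ring B in with the cycloaddition itself.

Key step: step 5

Assumption: the route is written for the enantiomer of the phosphoric acid that gives the (4S) chroman; the sense of induction cannot be derived with certainty for this substitution pattern.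

## Route

Step 1
Reactants: 1 4-bromo-2,6-dimethoxybenzaldehyde
Product: 2 4-bromo-2-hydroxy-6-methoxybenzaldehyde
Conditions: BCl3 (1.2 equiv, 1 M in CH2Cl2), CH2Cl2, −78 °C → rt; aq. HCl
Reagents that add atoms: none
Why: Chelation-directed ether cleavage: BCl3 binds the formyl oxygen and one ortho methoxy group, chloride removes that methyl, and the resulting six-membered aryloxyboron chelate resists a second demethylation; the aryl bromide is inert.

Step 2
Reactants: 2 4-bromo-2-hydroxy-6-methoxybenzaldehyde; 3 4-methoxyphenylmagnesium bromide (commercial THF solution)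
Product: 4 racemic 5-bromo-2-[hydroxy(4-methoxyphenyl)methyl]-3-methoxyphenol
Conditions: 3 (2.5 equiv), THF, −20 → 0 °C; sat. aq. NH4Cl; chromatography on Et3N-deactivated silica
Reagents that add atoms: none
Why: Grignard 1,2-addition: the first equivalent deprotonates the phenol and the second adds to the magnesium-chelated aldehyde, while bromine–magnesium exchange is negligible at this temperature; the carbinol centre is left racemic on purpose because step 5 erases it.

Step 3
Reactants: 5 2,4-dihydroxybenzaldehyde
Product: 6 2-hydroxy-4-(triisopropylsilyloxy)benzaldehyde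
Conditions: TIPSCl (1.05 equiv), imidazole (2.2 equiv), CH2Cl2, 0 °C → rt
Reagents that add atoms: chlorotri(propan-2-yl)silane, CC(C)[Si](Cl)(C(C)C)C(C)C
Why: Regioselective O-silylation: the 2-hydroxyl is locked in a hydrogen bond to the formyl group and is hindered, so the more acidic, exposed 4-hydroxyl reacts.

Step 4
Reactants: 6 2-hydroxy-4-(triisopropylsilyloxy)benzaldehyde
Product: 7 2-ethenyl-5-(triisopropylsilyloxy)phenol
Conditions: Ph3PCH3Br (2.5 equiv), KOtBu (2.4 equiv), THF, 0 °C → rt; product stored cold and used promptly
Reagents that add atoms: methyltriphenylphosphonium bromide, C[P+](c1ccccc1)(c1ccccc1)c1ccccc1.[Br-]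
Why: Wittig methylenation with excess unstabilised ylide: one equivalent is spent on the phenol and the phenoxide aldehyde still reacts; the aryl silyl ether is stable to the ylide.

Step 5
Reactants: 4 racemic 5-bromo-2-[hydroxy(4-methoxyphenyl)methyl]-3-methoxyphenol; 7 2-ethenyl-5-(triisopropylsilyloxy)phenol
Product: 9 2-[(2R,4S)-7-bromo-5-methoxy-4-(4-methoxyphenyl)-3,4-dihydro-2H-chromen-2-yl]-5-(triisopropylsilyloxy)phenol (cis-2,4-diarylchroman), via ortho-quinone methide 8 (not isolated)
Conditions: TRIP [3,3'-bis(2,4,6-triisopropylphenyl)-1,1'-binaphthalene-2,2'-diyl hydrogen phosphate] (10 mol%; catalyst enantiomer chosen to give (2R,4S)-9), 3 Å MS, toluene, 0 °C; 7 (1.5 equiv) added over 2 h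
Reagents that add atoms: none
Why: The chiral phosphoric acid protonates the benzylic hydroxyl of 4 and water leaves with push from the ortho hydroxyl, giving the planar ortho-quinone methide 8, so both enantiomers of 4 converge on one achiral intermediate. The catalyst then acts bifunctionally: its P–OH hydrogen-bonds the quinone methide oxygen and its P=O accepts a hydrogen bond from the phenol of 7, holding both partners in one chiral pocket. The styrene terminus bonds to the electrophilic exocyclic carbon slightly ahead of O–C bond formation at the benzylic styrene carbon, a concerted asynchronous inverse-electron-demand oxa-Diels–Alder reaction, which is the established reaction class for ortho-quinone methides generated in situ and ortho-hydroxystyrenes under chiral phosphoric acid catalysis. The one ring closed is the six-membered dihydropyran of the chroman, formed by [4+2] cycloaddition between the O=C–C=C heterodiene of 8 and the vinyl group of 7. C-4 (the future C-1) is set by the catalyst, which selects the face of the exocyclic carbon of the (E)-configured 8; C-2 follows from the endo approach of the styrene aryl group and is cis to C-4, but it is sacrificial. The step needs 4 to ionise in preference to protonation of 7, which the 4-methoxyphenyl group and the two ortho oxygens of ring C secure by stabilising 8. It needs head-to-tail regiochemistry, which the polarity of the partners secures, and attack by the vinyl group rather than by ring B, which the silyl group flanking both activated ring positions of 7 secures. The E and Z forms of 8 interconvert through the protonated form, so the reactive E geometry can be drawn off continuously.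

Step 6
Reactants: 9 2-[(2R,4S)-7-bromo-5-methoxy-4-(4-methoxyphenyl)-3,4-dihydro-2H-chromen-2-yl]-5-(triisopropylsilyloxy)phenol
Product: 10 5-bromo-2-[(1S)-3-[2-hydroxy-4-(triisopropylsilyloxy)phenyl]-1-(4-methoxyphenyl)propyl]-3-methoxyphenol
Conditions: Et3SiH (5 equiv), TFA (10 equiv), CH2Cl2, −20 → 0 °C
Reagents that add atoms: none
Why: Ionic hydrogenation of an activated benzylic ether, the established reductive opening of the flavan heterocycle: acid ionises the O–C-2 bond because C-2 carries an ortho-hydroxy, para-silyloxy aryl ring, and the silane delivers hydride. C-2 is erased, while no bond to C-4 is touched, so it becomes C-1 with (S) configuration; the aryl bromide and silyl ether survive, as they would not under catalytic hydrogenolysis.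

Step 7
Reactants: 10 5-bromo-2-[(1S)-3-[2-hydroxy-4-(triisopropylsilyloxy)phenyl]-1-(4-methoxyphenyl)propyl]-3-methoxyphenol
Product: 11 {4-[(3S)-3-(4-bromo-2,6-dimethoxyphenyl)-3-(4-methoxyphenyl)propyl]-3-methoxyphenoxy}tri(propan-2-yl)silane
Conditions: MeI (6 equiv), K2CO3 (4 equiv), anhydrous acetone, 45 °C
Reagents that add atoms: iodomethane, CI
Why: Williamson methylation of both phenoxides under mild heterogeneous base; the hindered aryl silyl ether should hold in anhydrous acetone, and C-1 is not acidic enough to be touched.

Step 8
Reactants: 11 {4-[(3S)-3-(4-bromo-2,6-dimethoxyphenyl)-3-(4-methoxyphenyl)propyl]-3-methoxyphenoxy}tri(propan-2-yl)silane; 12 4-ethenylphenyl acetate (4-acetoxystyrene)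
Product: 13 4-[(E)-2-{3,5-dimethoxy-4-[(1S)-1-(4-methoxyphenyl)-3-{2-methoxy-4-[(triisopropylsilyl)oxy]phenyl}propyl]phenyl}ethenyl]phenyl acetate
Conditions: Pd(OAc)2 (5 mol%), P(o-tol)3 (12 mol%), Et3N (3 equiv), 12 (1.5 equiv), DMF, 100 °C
Reagents that add atoms: none
Why: Mizoroki–Heck reaction: zerovalent palladium formed in situ inserts into the unhindered Ar–Br bond, the styrene inserts syn at its terminal carbon, and syn β-hydride elimination gives the (E)-stilbene; C-1 is remote and not epimerised by Et3N.

Step 9
Reactants: 13 4-[(E)-2-{3,5-dimethoxy-4-[(1S)-1-(4-methoxyphenyl)-3-{2-methoxy-4-[(triisopropylsilyl)oxy]phenyl}propyl]phenyl}ethenyl]phenyl acetate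
Product: 15 4-[(3S)-3-{4-[(E)-2-(4-hydroxyphenyl)ethenyl]-2,6-dimethoxyphenyl}-3-(4-methoxyphenyl)propyl]-3-methoxyphenol (CNP0182684.1), via silyl-protected stilbene phenol 14 (not isolated)
Conditions: K2CO3 (0.3 equiv), degassed MeOH/THF 1:1, rt, 1 h; then TBAF (1 M in THF, 1.5 equiv), rt; aq. NH4Cl; under argon
Reagents that add atoms: none
Why: Base-catalysed transesterification with methanol frees the ring D phenol, then fluoride cleaves the Si–O bond, driven by the strong Si–F bond; neither reagent affects the stilbene or C-1, and air is excluded because the electron-rich phenoxides oxidise easily.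

## Compound list

1 | 4-bromo-2,6-dimethoxybenzaldehyde | COc1cc(Br)cc(OC)c1C=O | starting material
2 | 4-bromo-2-hydroxy-6-methoxybenzaldehyde | COc1cc(Br)cc(O)c1C=O | intermediate
3 | 4-methoxyphenylmagnesium bromide | COc1ccc([Mg]Br)cc1 | starting material
4 | racemic 5-bromo-2-[hydroxy(4-methoxyphenyl)methyl]-3-methoxyphenol | COc1ccc(cc1)C(O)c1c(O)cc(Br)cc1OC | intermediate
5 | 2,4-dihydroxybenzaldehyde | O=Cc1ccc(O)cc1O | starting material
6 | 2-hydroxy-4-(triisopropylsilyloxy)benzaldehyde | O=Cc1ccc(O[Si](C(C)C)(C(C)C)C(C)C)cc1O | intermediate
7 | 2-ethenyl-5-(triisopropylsilyloxy)phenol | C=Cc1ccc(O[Si](C(C)C)(C(C)C)C(C)C)cc1O | intermediate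
8 | (6E)-3-bromo-5-methoxy-6-[(4-methoxyphenyl)methylidene]cyclohexa-2,4-dien-1-one (ortho-quinone methide, reactive E geometry drawn) | COc1ccc(cc1)/C=C1/C(=O)C=C(Br)C=C1OC | intermediate
9 | 2-[(2R,4S)-7-bromo-5-methoxy-4-(4-methoxyphenyl)-3,4-dihydro-2H-chromen-2-yl]-5-(triisopropylsilyloxy)phenol | COc1ccc(cc1)[C@@H]1C[C@@H](Oc2cc(Br)cc(OC)c12)c1ccc(O[Si](C(C)C)(C(C)C)C(C)C)cc1O | intermediate
10 | 5-bromo-2-[(1S)-3-[2-hydroxy-4-(triisopropylsilyloxy)phenyl]-1-(4-methoxyphenyl)propyl]-3-methoxyphenol | COc1ccc([C@H](CCc2ccc(O[Si](C(C)C)(C(C)C)C(C)C)cc2O)c2c(O)cc(Br)cc2OC)cc1 | intermediate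
11 | {4-[(3S)-3-(4-bromo-2,6-dimethoxyphenyl)-3-(4-methoxyphenyl)propyl]-3-methoxyphenoxy}tri(propan-2-yl)silane | COc1ccc([C@H](CCc2ccc(O[Si](C(C)C)(C(C)C)C(C)C)cc2OC)c2c(OC)cc(Br)cc2OC)cc1 | intermediate
12 | 4-ethenylphenyl acetate (4-acetoxystyrene) | CC(=O)Oc1ccc(C=C)cc1 | starting material
13 | 4-[(E)-2-{3,5-dimethoxy-4-[(1S)-1-(4-methoxyphenyl)-3-{2-methoxy-4-[(triisopropylsilyl)oxy]phenyl}propyl]phenyl}ethenyl]phenyl acetate | COc1ccc([C@H](CCc2ccc(O[Si](C(C)C)(C(C)C)C(C)C)cc2OC)c2c(OC)cc(/C=C/c3ccc(OC(C)=O)cc3)cc2OC)cc1 | intermediate
14 | 4-[(E)-2-{3,5-dimethoxy-4-[(1S)-1-(4-methoxyphenyl)-3-{2-methoxy-4-[(triisopropylsilyl)oxy]phenyl}propyl]phenyl}ethenyl]phenol | COc1ccc([C@H](CCc2ccc(O[Si](C(C)C)(C(C)C)C(C)C)cc2OC)c2c(OC)cc(/C=C/c3ccc(O)cc3)cc2OC)cc1 | intermediate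
15 | 4-[(3S)-3-{4-[(E)-2-(4-hydroxyphenyl)ethenyl]-2,6-dimethoxyphenyl}-3-(4-methoxyphenyl)propyl]-3-methoxyphenol | COc1ccc([C@H](CCc2ccc(O)cc2OC)c2c(OC)cc(/C=C/c3ccc(O)cc3)cc2OC)cc1 | target

## Step count and risks

Total: 9 steps. Longest linear sequence: 7 steps (steps 1, 2, 5, 6, 7, 8, 9; the branch through steps 3 and 4 is equally long).

**Step 5 (key step).** The most likely failure is poor enantioface selectivity. The methoxy group flanking the exocyclic carbon of 8 strains the reactive E geometry, so the Z form or a loosely bound ion pair may react and erode catalyst control. Acid-induced oligomerisation of the electron-rich styrene may also compete.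

Fallback: setting out again from 4 and 7, the cycloaddition is run with an achiral acid (diphenyl hydrogen phosphate, toluene, 0 °C). This should give the racemic cis chroman, that is 9 together with its mirror image, the (2S,4R)-chroman F1. Preparative chromatography on a chiral stationary phase separates the two, and the route is rejoined at 9.

**Step 6.** The most likely failure is slow hydride capture. The ring-opened cation re-closes reversibly. By losing the ring B phenolic proton it can also become a neutral ortho-quinone methide, which may dimerise or alkylate other electron-rich rings faster than the silane reduces it. Forcing the acid would then cost the silyl ether.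

Fallback: setting out from 9, the ring B phenol is methylated first (MeI, K2CO3, acetone). This gives (2R,4S)-7-bromo-5-methoxy-2-[2-methoxy-4-(triisopropylsilyloxy)phenyl]-4-(4-methoxyphenyl)chroman F2. Its cation cannot shed a proton to a neutral ortho-quinone methide. Et3SiH/TFA then gives the ring C monophenol 5-bromo-3-methoxy-2-[(1S)-1-(4-methoxyphenyl)-3-[2-methoxy-4-(triisopropylsilyloxy)phenyl]propyl]phenol F3. Methylation of F3 returns to the route at 11.

**Step 7.** The most likely failure is base-induced loss of the silyl group from ring B, followed by methylation of the freed oxygen. That would irreversibly erase the distinction between the free and methylated phenols.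

Fallback: setting out from 10, both phenols are methylated by Mitsunobu etherification (MeOH, PPh3, diisopropyl azodicarboxylate, THF, 0 °C → rt). This runs under neutral conditions and returns directly to 11. No new compound arises (entry F0).

**Step 8.** The most likely failure is sluggish oxidative addition into the electron-rich bromide at the temperature needed. Catalyst decomposition, thermal loss of the acetate and competing α-arylation to a 1,1-diarylethene could follow.

Fallback: the coupling polarity is reversed. Setting out from 11, Suzuki–Miyaura vinylation with potassium vinyltrifluoroborate (PdCl2(dppf), Et3N, n-PrOH, 90 °C) gives {4-[(3S)-3-(4-ethenyl-2,6-dimethoxyphenyl)-3-(4-methoxyphenyl)propyl]-3-methoxyphenoxy}tri(propan-2-yl)silane F4. Heck coupling of F4 with the far more reactive 4-iodophenyl acetate (Pd(OAc)2, NaHCO3, Bu4NCl, DMF, 60 °C) returns to the route at 13.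

## Further compounds

F1 | step 5 | 2-[(2S,4R)-7-bromo-5-methoxy-4-(4-methoxyphenyl)-3,4-dihydro-2H-chromen-2-yl]-5-(triisopropylsilyloxy)phenol (enantiomer of 9) | COc1ccc(cc1)[C@H]1C[C@H](Oc2cc(Br)cc(OC)c12)c1ccc(O[Si](C(C)C)(C(C)C)C(C)C)cc1O
F2 | step 6 | (2R,4S)-7-bromo-5-methoxy-2-[2-methoxy-4-(triisopropylsilyloxy)phenyl]-4-(4-methoxyphenyl)chroman | COc1ccc(cc1)[C@@H]1C[C@@H](Oc2cc(Br)cc(OC)c12)c1ccc(O[Si](C(C)C)(C(C)C)C(C)C)cc1OC
F3 | step 6 | 5-bromo-3-methoxy-2-[(1S)-1-(4-methoxyphenyl)-3-[2-methoxy-4-(triisopropylsilyloxy)phenyl]propyl]phenol | COc1ccc([C@H](CCc2ccc(O[Si](C(C)C)(C(C)C)C(C)C)cc2OC)c2c(O)cc(Br)cc2OC)cc1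
F0 | step 7 | none | none
F4 | step 8 | {4-[(3S)-3-(4-ethenyl-2,6-dimethoxyphenyl)-3-(4-methoxyphenyl)propyl]-3-methoxyphenoxy}tri(propan-2-yl)silane | COc1ccc([C@H](CCc2ccc(O[Si](C(C)C)(C(C)C)C(C)C)cc2OC)c2c(OC)cc(C=C)cc2OC)cc1
A1 | alternative 1 | methyl (4S)-4-(4-bromo-2,6-dimethoxyphenyl)-4-(4-methoxyphenyl)-2-[2-methoxy-4-(triisopropylsilyloxy)phenyl]butanoate (C-2 as a mixture) | COc1ccc(cc1)[C@H](CC(C(=O)OC)c1ccc(O[Si](C(C)C)(C(C)C)C(C)C)cc1OC)c1c(OC)cc(Br)cc1OC
A2 | alternative 1 | 5-bromo-2-ethenyl-1,3-dimethoxybenzene | C=Cc1c(OC)cc(Br)cc1OC
A3 | alternative 1 | methyl 2-bromo-2-[2-methoxy-4-(triisopropylsilyloxy)phenyl]acetate | COC(=O)C(Br)c1ccc(O[Si](C(C)C)(C(C)C)C(C)C)cc1OC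
A4 | alternative 1 | 4-methoxyphenylboronic acid | COc1ccc(cc1)B(O)O
A5 | alternative 2 | methyl (4S)-2-hydroxy-4-(4-methoxyphenyl)-5-oxo-3,4,5,6,7,8-hexahydro-2H-chromene-7-carboxylate (lactol of the Michael adduct) | COc1ccc(cc1)[C@H](CC(O)O2)C1=C2CC(CC1=O)C(=O)OC
A6 | alternative 2 | methyl 3,5-dioxocyclohexane-1-carboxylate | COC(=O)C1CC(=O)CC(=O)C1
A7 | alternative 2 | (E)-3-(4-methoxyphenyl)prop-2-enal | COc1ccc(/C=C/C=O)cc1
A8 | alternative 3 | (2R,4S)-7-bromo-5-methoxy-4-(4-methoxyphenyl)-2-[(trans-2-phenylcyclohexyl)oxy]chroman (cis acetal) | COc1ccc(cc1)[C@@H]1C[C@H](O[C@H]2CCCC[C@@H]2c2ccccc2)Oc2cc(Br)cc(OC)c12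
A9 | alternative 3 | 5-bromo-2-formyl-3-methoxyphenyl tert-butyl carbonate | COc1cc(Br)cc(OC(=O)OC(C)(C)C)c1C=O
A10 | alternative 3 | enantiopure trans-2-phenylcyclohexyl vinyl ether | C=CO[C@H]1CCCC[C@@H]1c1ccccc1
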